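**Design of a total synthesis of CNP0306954.0 (compound 18) by a Michael–Claisen construction of ring B**

## The problem

Target 18 joins three rings in a row: a resorcinol ring A carrying a propyl group, a second resorcinol ring B, and a 4-hydroxy-2-pyranone ring C. Rings A and B meet in a diaryl ketone whose carbonyl carbon lies between four ortho substituents (oxygen and propyl on ring A, oxygen and the CH2 arm on ring B). Ring C hangs from C6' of ring B through a single methylene. The molecule has no stereocentre, so nothing has to be controlled in the product, and a stereocentre made on the way is acceptable only if aromatisation removes it. Three features will not stand rough treatment: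

- the pyranone is an acidic enol lactone, opened by hot hydroxide or alkoxide and nucleophilic at C3 and C5;
- the four phenols make rings A and B easy to oxidise and to halogenate;
- the ketone oxygen stands 1,5 to the first carbon beyond the arm CH2, so an aldehyde or acetal at that carbon closes onto the ketone under acid to a 2-benzopyrylium ion.

The crowded ketone is awkward to make by joining two finished rings and, once made, is almost inert to nucleophiles. The key step rests on the substitution of ring B: the oxygens on C2' and C4' are 1,3 to each other, the acyl group sits on C1' and the carbon arm on C6'. This is the pattern of a 4-acyl-5-alkylcyclohexane-1,3-dione after loss of two hydrogens. In that dione C1'–C6' is a Michael bond and C2'–C3' a Claisen bond between a ring A β-keto ester (C1', C2') and a methyl enone (C3' to C6' with the arm).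

## Retrosynthesis

**18 to 17 (four O–CH3 bonds).** The free phenols are traced back to methyl ethers in 17. Methyl is the only phenol protection expected to survive AlCl3, methoxide, HI in methanol, a lithium dienolate and 110 °C. The cost is one Lewis-acid step at the end, which must cleave four aryl ethers and leave the enol lactone alone.

**17 to 15 to 12 + 13 (pyranone O1–C2 and C5–C6).** Ring C is opened at the lactone bond to acylketene 16, which comes from dioxinone 15 by loss of acetone. Compound 15 is cut between the arm carbonyl and the dioxinone methyl carbon, giving arylacetic acid 12 (as imidazolide 14) and the four-carbon unit 13. Against a Dieckmann closure at the dihydro level, this cut delivers the pyranone at the right oxidation state and closes it under neutral, thermal conditions. The forward reaction has to acylate the dienolate of 13 at its γ-carbon while the diaryl ketone looks on.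

**12 to 11 to 10 to 9 (oxidation level, one O–CH3, dehydrogenation).** The acid carbon is traced to a primary alcohol, the C2' methyl ether to the phenol, and the arene to the cyclohexane-1,3-dione 9. The arm is carried at the alcohol level on purpose:

- an aldehyde or acetal at this carbon would close onto the ketone in the acidic aromatisation and end as a 2-benzopyrylium ion;
- an ester would make the γ-CH2 of the enone partner too acidic for a clean Michael addition;
- a silyl ether is inert in the ring construction and falls off in the aromatisation medium.

Iodine in methanol is asked to do three things in one operation: dehydrogenate the ring, methylate the C4' oxygen and free the alcohol.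

**9 to 4 + 7 (C1'–C6' and C2'–C3', the key disconnection).** Both bonds are cut at once, removing ring B and leaving a ring A β-keto ester 4 and a six-carbon enone 7. The neighbouring cut at the aryl–carbonyl bond C1'–CO would have to join two rings at their most hindered carbons and needs ring A as a benzoic acid, which resorcinol 1 does not offer directly. Here the crowded ketone is already present in 4, where it was made at an open position with a small acyl chloride, and ring B is built around it. The forward reaction needs conjugate addition of 4 to 7, then closure onto the ester and not onto the aryl ketone.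

**4 to 2 + 3, and 2 to 1 (aryl–CO bond, two O–CH3).** The keto ester is cut at the aryl–carbonyl bond to dimethyl ether 2 and methyl malonyl chloride 3. The acylation must go to C4 of 2 (ortho to propyl and one methoxy, para to the other) and not to C2 between the methoxy groups, and must not cleave an ether. Compound 2 is the bis-methyl ether of commercial 5-propylresorcinol 1.

**7 to 5 + 6 (C3=C4).** The enone is cut at its double bond to the commercial silyloxy aldehyde 5 and the acetonyl ylide 6. A ketone-stabilised ylide should give the E-alkene in one step.

## Roads not taken

**Alternative 1:** Ring B would be bought aromatic and both of its carbon substituents installed at once by inserting an aryne into the CH2–CO bond of keto ester 4. CsF would release the aryne from 3,5-dimethoxy-2-(trimethylsilyl)phenyl triflate A2. The enolate carbon of 4 adds meta to the methoxy group, the aryl anion closes onto the ketone, and fragmentation of the four-membered alkoxide gives methyl 2-[2-(2,4-dimethoxy-6-propylbenzoyl)-3,5-dimethoxyphenyl]acetate A1.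

- Merits: the regiochemistry is right, ring B never leaves the aromatic state, and A1 is the methyl ester of acid 12. Insertion plus saponification would replace steps 3 to 7. Even with about three to four steps for A2, this road is shorter on paper and more convergent.
- Weak point: the second stage of the insertion requires the aryl anion to add to the ketone of 4, which lies between a methoxy and a propyl group and is electron-rich. Proton transfer and simple α-arylation without C–C cleavage are the likely outcome.
- Comparison: the chosen plan is longer, but it uses the same inertness of that ketone as its source of selectivity in step 4 and needs only bulk reagents.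

**Alternative 2:** Ring A would be made by biomimetic folding. The cut is the C1–C6 bond of ring A. Aqueous KOH would open the pyranone ring of 2-[2-(2,4-dimethoxy-6-methylphenyl)-2-oxoethyl]-6-propyl-4H-pyran-4-one A4. The methylene next to the aryl ketone then adds to the butyryl carbonyl, and dehydration gives (2,4-dihydroxy-6-propylphenyl)(2,4-dimethoxy-6-methylphenyl)methanone A3.

- Merits: the oxygen pattern of ring A follows from the chain, and the crowded ketone is again present before the ring is closed.
- Weak points: the key step is spent on the ring that can be bought (1 already has ring A), and A3 carries a methyl group where the target needs CH2–pyranone. That benzylic carbon would have to be metalated or halogenated and then acylated next to a diaryl ketone and two free phenols. Hot KOH also rules out an earlier pyranone ring C.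
- Comparison: A3 might be reached in fewer steps than 11, but the hardest bond of the target would still be open. The chosen plan sets the functionalised arm during ring construction.

**Alternative 3:** Ring C would be closed at carbon. The cut is the pyranone C3–C4 bond. LiN(SiMe3)2 would deprotonate the acetate of methyl 3-acetoxy-4-[2-(2,4-dimethoxy-6-propylbenzoyl)-3,5-dimethoxyphenyl]butanoate A6, and the enolate would attack the methyl ester to give the racemic dihydropyranone A5 (6-{[2-(2,4-dimethoxy-6-propylbenzoyl)-3,5-dimethoxyphenyl]methyl}-4-hydroxy-5,6-dihydro-2H-pyran-2-one).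

- Merits: the closure is a mild and dependable Dieckmann reaction, as reliable as step 9, and it avoids an acylketene.
- Weak points: A5 is two hydrogens short of the pyranone, and dehydrogenation across C5–C6 of such a lactone is not dependable. A stereocentre is made only to be destroyed. A6 requires an aldol reaction on an aldehyde-level arm, the group that cyclises onto the ketone. Loss of acetate from the ester enolate competes with ring closure.
- Comparison: this road says nothing about the benzophenone core, so it answers the easier half of the problem. The chosen plan reaches ring C at the right oxidation level in two steps from 12.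

Key step: step 4

## Route

Remark: dione 9 is a mixture of keto and enol tautomers. It is written as the enol hydrogen-bonded to the aroyl carbonyl, which leaves C5 as its only stereocentre (racemic).

Remark: in step 5 the methyl group from methanol is assumed to end on the C4' oxygen, the C2' oxygen staying as the chelated phenol. Step 6 converges any other distribution on 11.

Step 1
Reactants: 1 5-propylresorcinol
Product: 2 1,3-dimethoxy-5-propylbenzene
Conditions: MeI (2.5 equiv), K2CO3 (3 equiv), acetone, reflux
Reagents that add atoms: iodomethane, CI
Why: Williamson etherification of both phenols; methyl ethers should survive AlCl3, methoxide, HI in methanol and the lithium dienolate used later.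

Step 2
Reactants: 2 1,3-dimethoxy-5-propylbenzene; 3 methyl malonyl chloride (methyl 3-chloro-3-oxopropanoate)
Product: 4 methyl 3-(2,4-dimethoxy-6-propylphenyl)-3-oxopropanoate
Conditions: AlCl3 (2.2 equiv), CH2Cl2, −10 → 0 °C; ice, 1 M HCl
Reagents that add atoms: none
Why: Friedel–Crafts acylation; the acylium ion should attack C4 of 2, ortho to one methoxy group and para to the other, since the position between the two methoxy groups is more hindered and lacks a para donor. Low temperature should keep AlCl3 from cleaving the ether next to the new ketone.

Step 3
Reactants: 5 3-[(tert-butyldimethylsilyl)oxy]propanal; 6 1-(triphenylphosphoranylidene)propan-2-one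
Product: 7 (E)-6-[(tert-butyldimethylsilyl)oxy]hex-3-en-2-one
Conditions: CH2Cl2, 20 → 40 °C
Reagents that add atoms: none
Why: Wittig olefination with a ketone-stabilised ylide, which should give the E-enone under thermodynamic control of the oxaphosphetane; the ylide is too weak a base to eliminate the β-silyloxy aldehyde.

Step 4
Reactants: 4 methyl 3-(2,4-dimethoxy-6-propylphenyl)-3-oxopropanoate; 7 (E)-6-[(tert-butyldimethylsilyl)oxy]hex-3-en-2-one
Product: 9 racemic 5-{2-[(tert-butyldimethylsilyl)oxy]ethyl}-4-(2,4-dimethoxy-6-propylbenzoyl)-3-hydroxycyclohex-3-en-1-one, via Michael adduct 8 (not isolated)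
Conditions: NaOMe (1.2 equiv), MeOH, 0 °C, slow addition of 7 (1.1 equiv), 0 → 20 °C; then 60 °C; 1 M HCl to pH 4 at 0 °C
Reagents that add atoms: none
Why: Methoxide converts 4 into its stabilised enolate, which adds through carbon to C4 of enone 7 (Michael addition, C1'–C6' bond) to give adduct 8. In 8 only the methyl-side enolate of the methyl ketone can reach a carbonyl group through a six-membered transition state; it attacks the methyl ester (Claisen condensation of the Dieckmann kind, 6-exo-trig, C2'–C3' bond), and loss of methoxide followed by deprotonation of the resulting vinylogous acid makes the closure irreversible. The closest known reaction type is the Michael–Claisen annulation of malonates and β-keto esters with alk-3-en-2-ones that gives 5-alkylcyclohexane-1,3-diones on the way to 5-alkylresorcinols. The one new stereocentre (C5 of 9, the later C6') is formed without control as a racemate, and none is needed because step 5 removes it. The selectivity that matters is ester against aryl ketone as the electrophile: the aryl ketone lies between a methoxy and a propyl group, is twisted out of plane and is electron-rich, so aldol addition to it should be slow and reversible while the dione enolate is a sink. Conjugate addition in preference to carbonyl addition follows from the soft, stabilised donor. Keeping free methoxide low during the Michael stage and adding 7 slowly should hold back γ-deprotonation of 7 and loss of silanolate; once 8 has formed, the silyloxyethyl arm is no longer β to an acidic position.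

Step 5
Reactants: 9 racemic 5-{2-[(tert-butyldimethylsilyl)oxy]ethyl}-4-(2,4-dimethoxy-6-propylbenzoyl)-3-hydroxycyclohex-3-en-1-one
Product: 10 (2,4-dimethoxy-6-propylphenyl)[2-hydroxy-6-(2-hydroxyethyl)-4-methoxyphenyl]methanone
Conditions: I2 (2.2 equiv), MeOH, reflux; aq. Na2S2O3, then 1 M HCl/THF, 20 °C, brief
Reagents that add atoms: methanol, CO
Why: Iodine–methanol aromatisation of an acylated cyclohexane-1,3-dione: the acid formed turns the vinylogous acid into its methyl enol ether at the unhindered C4' oxygen, and α-iodination with loss of HI gives the arene, the C2' oxygen remaining as the phenol chelated to the ketone. The same acidic methanol cleaves the primary silyl ether, and the dilute acid wash reopens any cyclic ketal formed between the freed alcohol and the ketone.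

Step 6
Reactants: 10 (2,4-dimethoxy-6-propylphenyl)[2-hydroxy-6-(2-hydroxyethyl)-4-methoxyphenyl]methanone
Product: 11 (2,4-dimethoxy-6-propylphenyl)[2-(2-hydroxyethyl)-4,6-dimethoxyphenyl]methanone
Conditions: MeI (1.5 equiv), K2CO3 (2 equiv), DMF, 40 °C
Reagents that add atoms: iodomethane, CI
Why: Williamson etherification; carbonate deprotonates the chelated phenol but not the primary alcohol, so only the phenol is methylated. Any regioisomeric or unmethylated resorcinol carried over from step 5 should converge on 11.

Step 7
Reactants: 11 (2,4-dimethoxy-6-propylphenyl)[2-(2-hydroxyethyl)-4,6-dimethoxyphenyl]methanone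
Product: 12 2-[2-(2,4-dimethoxy-6-propylbenzoyl)-3,5-dimethoxyphenyl]acetic acid
Conditions: TEMPO (0.1 equiv), NaClO2 (2 equiv), NaOCl (0.05 equiv), MeCN/sodium phosphate buffer pH 6.7, 35 °C
Reagents that add atoms: sodium chlorite, [Na+].[O-]Cl=O
Why: Oxoammonium-catalysed oxidation of a 2-arylethanol to the arylacetic acid with chlorite as terminal oxidant; the aldehyde is oxidised as soon as it forms in a near-neutral buffer, so it should not close onto the ketone. Hypochlorite is present only in catalytic amount, which should spare the electron-rich rings from chlorination.

Step 8
Reactants: 12 2-[2-(2,4-dimethoxy-6-propylbenzoyl)-3,5-dimethoxyphenyl]acetic acid; 13 2,2,6-trimethyl-4H-1,3-dioxin-4-one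
Product: 15 6-{3-[2-(2,4-dimethoxy-6-propylbenzoyl)-3,5-dimethoxyphenyl]-2-oxopropyl}-2,2-dimethyl-4H-1,3-dioxin-4-one, via acyl imidazolide 14 (not isolated)
Conditions: CDI (1.05 equiv), THF, 20 °C; then added to 13 (3 equiv) and LiN(SiMe3)2 (3 equiv), THF, −78 → −40 °C; aq. NH4Cl
Reagents that add atoms: none
Why: Crossed Claisen acylation of the lithium dienolate of 13 at its γ-carbon by the acyl imidazolide, a standard route to 6-(2-oxoalkyl)dioxinones. The excess dienolate takes up the acidic product, and the diaryl ketone with four ortho substituents should not be attacked.

Step 9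
Reactants: 15 6-{3-[2-(2,4-dimethoxy-6-propylbenzoyl)-3,5-dimethoxyphenyl]-2-oxopropyl}-2,2-dimethyl-4H-1,3-dioxin-4-one
Product: 17 6-{[2-(2,4-dimethoxy-6-propylbenzoyl)-3,5-dimethoxyphenyl]methyl}-4-hydroxy-2H-pyran-2-one, via acylketene 16 (not isolated)
Conditions: toluene, 110 °C
Reagents that add atoms: none
Why: Thermal retro-hetero-Diels–Alder loss of acetone gives the acylketene, which is trapped by the enol oxygen of the δ-ketone in a six-membered lactonisation and tautomerises to the 4-hydroxy-2-pyranone. No acid or base is present, so the arm cannot cyclise onto the diaryl ketone.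

Step 10
Reactants: 17 6-{[2-(2,4-dimethoxy-6-propylbenzoyl)-3,5-dimethoxyphenyl]methyl}-4-hydroxy-2H-pyran-2-one
Product: 18 6-{[2-(2,4-dihydroxy-6-propylbenzoyl)-3,5-dihydroxyphenyl]methyl}-4-hydroxy-2H-pyran-2-one (CNP0306954.0)
Conditions: BBr3 (10 equiv), CH2Cl2, −78 → 20 °C; MeOH, then H2O
Reagents that add atoms: none
Why: Lewis-acid cleavage of aryl methyl ethers by bromide attack on the boron-complexed ether; the two ethers ortho to the ketone are helped by chelation and the two para ethers follow at 20 °C. 4-Hydroxy-2-pyranones and hindered diaryl ketones are known to tolerate BBr3, and the low temperature should keep the complexed ketone from reacting with pyranone C5.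

## Compound list

1 | 5-propylresorcinol | CCCc1cc(O)cc(O)c1 | starting material
2 | 1,3-dimethoxy-5-propylbenzene | CCCc1cc(OC)cc(OC)c1 | intermediate
3 | methyl malonyl chloride (methyl 3-chloro-3-oxopropanoate) | COC(=O)CC(=O)Cl | starting material
4 | methyl 3-(2,4-dimethoxy-6-propylphenyl)-3-oxopropanoate | CCCc1cc(OC)cc(OC)c1C(=O)CC(=O)OC | intermediate
5 | 3-[(tert-butyldimethylsilyl)oxy]propanal | O=CCCO[Si](C)(C)C(C)(C)C | starting material
6 | 1-(triphenylphosphoranylidene)propan-2-one | CC(=O)C=P(c1ccccc1)(c1ccccc1)c1ccccc1 | starting material
7 | (E)-6-[(tert-butyldimethylsilyl)oxy]hex-3-en-2-one | CC(=O)/C=C/CCO[Si](C)(C)C(C)(C)C | intermediate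
8 | Michael adduct, methyl 3-{2-[(tert-butyldimethylsilyl)oxy]ethyl}-2-(2,4-dimethoxy-6-propylbenzoyl)-5-oxohexanoate (racemic mixture of diastereomers, formed in the flask) | CCCc1cc(OC)cc(OC)c1C(=O)C(C(=O)OC)C(CCO[Si](C)(C)C(C)(C)C)CC(C)=O | intermediate
9 | racemic 5-{2-[(tert-butyldimethylsilyl)oxy]ethyl}-4-(2,4-dimethoxy-6-propylbenzoyl)-3-hydroxycyclohex-3-en-1-one (enol form of the 4-aroyl-5-substituted cyclohexane-1,3-dione) | CCCc1cc(OC)cc(OC)c1C(=O)C1=C(O)CC(=O)CC1CCO[Si](C)(C)C(C)(C)C | intermediate
10 | (2,4-dimethoxy-6-propylphenyl)[2-hydroxy-6-(2-hydroxyethyl)-4-methoxyphenyl]methanone | CCCc1cc(OC)cc(OC)c1C(=O)c1c(O)cc(OC)cc1CCO | intermediate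
11 | (2,4-dimethoxy-6-propylphenyl)[2-(2-hydroxyethyl)-4,6-dimethoxyphenyl]methanone | CCCc1cc(OC)cc(OC)c1C(=O)c1c(OC)cc(OC)cc1CCO | intermediate
12 | 2-[2-(2,4-dimethoxy-6-propylbenzoyl)-3,5-dimethoxyphenyl]acetic acid | CCCc1cc(OC)cc(OC)c1C(=O)c1c(OC)cc(OC)cc1CC(=O)O | intermediate
13 | 2,2,6-trimethyl-4H-1,3-dioxin-4-one | CC1=CC(=O)OC(C)(C)O1 | starting material
14 | acyl imidazolide, 2-[2-(2,4-dimethoxy-6-propylbenzoyl)-3,5-dimethoxyphenyl]-1-(1H-imidazol-1-yl)ethan-1-one (formed in the flask) | CCCc1cc(OC)cc(OC)c1C(=O)c1c(OC)cc(OC)cc1CC(=O)n1ccnc1 | intermediate
15 | 6-{3-[2-(2,4-dimethoxy-6-propylbenzoyl)-3,5-dimethoxyphenyl]-2-oxopropyl}-2,2-dimethyl-4H-1,3-dioxin-4-one | CCCc1cc(OC)cc(OC)c1C(=O)c1c(OC)cc(OC)cc1CC(=O)CC1=CC(=O)OC(C)(C)O1 | intermediate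
16 | acylketene, 6-[2-(2,4-dimethoxy-6-propylbenzoyl)-3,5-dimethoxyphenyl]-3,5-dioxohex-1-en-1-one (formed in the flask) | CCCc1cc(OC)cc(OC)c1C(=O)c1c(OC)cc(OC)cc1CC(=O)CC(=O)C=C=O | intermediate
17 | 6-{[2-(2,4-dimethoxy-6-propylbenzoyl)-3,5-dimethoxyphenyl]methyl}-4-hydroxy-2H-pyran-2-one | CCCc1cc(OC)cc(OC)c1C(=O)c1c(OC)cc(OC)cc1Cc1cc(O)cc(=O)o1 | intermediate
18 | 6-{[2-(2,4-dihydroxy-6-propylbenzoyl)-3,5-dihydroxyphenyl]methyl}-4-hydroxy-2H-pyran-2-one (CNP0306954.0) | CCCc1cc(O)cc(O)c1C(=O)c1c(O)cc(O)cc1Cc1cc(O)cc(=O)o1 | target

## Step count and risk

Total step count: 10. Longest linear sequence: 9 steps (steps 1, 2 and 4 to 10, from 1); step 3 is a one-step branch.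

Least certain steps, in order of concern:

**Step 4 (key step).** The most likely failure is consumption of enone 7 by base before it is captured: γ-deprotonation and loss of silanolate give a dienone that polymerises or adds the donor at the wrong carbon. A slower Claisen closure would also leave time for retro-Michael cleavage or for closure onto the aryl ketone. The fallback separates the two bond formations and removes alkoxide from the first. From 4 and 7, the conjugate addition is run with catalytic DBU in MeCN at 0 °C and adduct 8 is isolated. The ring is then closed with KOt-Bu in THF at 0 °C, a base that can neither transesterify nor cleave the product. The route is rejoined at 9, and no compound outside the list arises (F0).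

**Step 5.** The acidic methanol may overreact with the product: the freed alcohol can close onto the ketone, methylation can spread over both ring B oxygens, and the new electron-rich ring can be iodinated. The fallback replaces oxidative etherification by bromination and dehydrobromination. From 9, Br2 (1.0 equiv) in DMF at 0 °C and then 80 °C, with an aqueous HCl work-up that completes the desilylation, should give the free resorcinol [2,4-dihydroxy-6-(2-hydroxyethyl)phenyl](2,4-dimethoxy-6-propylphenyl)methanone F1. Both phenols of F1 are then methylated with MeI and K2CO3 in DMF, which rejoins the route at 11 and bypasses 10.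

**Step 8.** Proton transfer from the acidic benzylic CH2 of 14 to the dienolate may outrun acylation, and the product may be acylated a second time, both at the cost of conversion. The fallback forms the C–C bond at the aldehyde level, where proton transfer is not destructive. From 11, Dess–Martin periodinane buffered with NaHCO3 should give 2-[2-(2,4-dimethoxy-6-propylbenzoyl)-3,5-dimethoxyphenyl]acetaldehyde F2, which is used at once and kept away from acid. Vinylogous aldol addition of the lithium dienolate of 13 at −78 °C should give racemic 6-{3-[2-(2,4-dimethoxy-6-propylbenzoyl)-3,5-dimethoxyphenyl]-2-hydroxypropyl}-2,2-dimethyl-4H-1,3-dioxin-4-one F3. A second Dess–Martin oxidation rejoins the route at 15 and bypasses 12 and 14.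

**Step 2.** AlCl3 may cleave the methoxy group next to the new ketone, after which the phenol closes onto the ester. The bifunctional acyl chloride may also condense with itself, or some acylation may occur between the two methoxy groups. The fallback builds the keto ester in two stages with a simpler electrophile. From 2, acetyl chloride and SnCl4 in CH2Cl2 at −20 °C should give 1-(2,4-dimethoxy-6-propylphenyl)ethan-1-one F4. Claisen methoxycarbonylation of its enolate with NaH and dimethyl carbonate in THF rejoins the route at 4.

## Further compounds

F0 | step 4 | none | none
F1 | step 5 | [2,4-dihydroxy-6-(2-hydroxyethyl)phenyl](2,4-dimethoxy-6-propylphenyl)methanone | CCCc1cc(OC)cc(OC)c1C(=O)c1c(O)cc(O)cc1CCO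
F2 | step 8 | 2-[2-(2,4-dimethoxy-6-propylbenzoyl)-3,5-dimethoxyphenyl]acetaldehyde | CCCc1cc(OC)cc(OC)c1C(=O)c1c(OC)cc(OC)cc1CC=O
F3 | step 8 | racemic 6-{3-[2-(2,4-dimethoxy-6-propylbenzoyl)-3,5-dimethoxyphenyl]-2-hydroxypropyl}-2,2-dimethyl-4H-1,3-dioxin-4-one | CCCc1cc(OC)cc(OC)c1C(=O)c1c(OC)cc(OC)cc1CC(O)CC1=CC(=O)OC(C)(C)O1
F4 | step 2 | 1-(2,4-dimethoxy-6-propylphenyl)ethan-1-one | CCCc1cc(OC)cc(OC)c1C(C)=O
A1 | alternative 1 | methyl 2-[2-(2,4-dimethoxy-6-propylbenzoyl)-3,5-dimethoxyphenyl]acetate | CCCc1cc(OC)cc(OC)c1C(=O)c1c(OC)cc(OC)cc1CC(=O)OC
A2 | alternative 1 | 3,5-dimethoxy-2-(trimethylsilyl)phenyl trifluoromethanesulfonate | COc1cc(OC)c([Si](C)(C)C)c(OS(=O)(=O)C(F)(F)F)c1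
A3 | alternative 2 | (2,4-dihydroxy-6-propylphenyl)(2,4-dimethoxy-6-methylphenyl)methanone | CCCc1cc(O)cc(O)c1C(=O)c1c(OC)cc(OC)cc1C
A4 | alternative 2 | 2-[2-(2,4-dimethoxy-6-methylphenyl)-2-oxoethyl]-6-propyl-4H-pyran-4-one | CCCc1cc(=O)cc(CC(=O)c2c(OC)cc(OC)cc2C)o1
A5 | alternative 3 | racemic 6-{[2-(2,4-dimethoxy-6-propylbenzoyl)-3,5-dimethoxyphenyl]methyl}-4-hydroxy-5,6-dihydro-2H-pyran-2-one | O=C1C=C(O)CC(Cc2cc(OC)cc(OC)c2C(=O)c2c(OC)cc(OC)cc2CCC)O1
A6 | alternative 3 | methyl 3-acetoxy-4-[2-(2,4-dimethoxy-6-propylbenzoyl)-3,5-dimethoxyphenyl]butanoate | CCCc1cc(OC)cc(OC)c1C(=O)c1c(OC)cc(OC)cc1CC(OC(C)=O)CC(=O)OC
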